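The earlier runs and the new flask come from a simulation from invented constants; noise was put on by code.

41.4 was the number I started from: the free monomer charged, 0.58 M, over the initiator charged, 14 mM. I called it the ceiling G, the monomer units per chain in this flask if each initiator begins one chain and each monomer unit enters a chain.

- Monday's: free monomer 0.58 M; initiator 14 mM; the very flask that is asked about, followed so far
- flask: free monomer 0.58 M; initiator 14 mM; time 3.0 d

Monday's run (percent of the free monomer charged)

| time / h | monomer in chains / % | free monomer / % |
|---|---|---|
| 0.500 | 3.2 | 95.4 |
| 1.33 | 7.6 | 89.5 |
| 2.50 | 12.6 | 81.1 |
| 4.00 | 19.1 | 72.9 |
| 6.00 | 26.2 | 62.1 |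

(readings scatter by 0.3 percentage points)

- the average divides the monomer in chains by the number of chains begun, living and dead together
- what was read earlier has a scatter of 0.3 percentage points, one standard deviation
- the earlier runs do not show the number of chains; that part of a forecast is a guess

- average number of monomer units in a chain (chains begun, living or dead) at 3.0 d
- part of the free monomer that has reacted at 3.0 d

1. The average chain length dp (degree of polymerisation) divides monomer in chains by chains begun. Monday's readings do not show the chains, so one chain per initiator was my guess, and that gave dp = G × s, with s the part of the free monomer charged that stands in chains.
2. At the early end, Monday's reading at 6.00 h put a share f = 69.1% of the reacted free monomer in chains.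
3. At the late end, taking the fall of free monomer as first order, I read from the same reading a constant k = 0.0794 h⁻¹, a half-life of 8.73 h, much shorter than 3.0 d. So I expected nearly all of the free monomer in this flask to have reacted, c = 99.7%.
4. Joining the ends, I took s = f × c, supposing the share f held to the end, and my own estimate of dp came to 28.5.
5. The forecast, a different reckoning from mine, gave 30 and 96%, and said of its chain length: "Incomplete efficiency raises this and transfer lowers it, so this is a guess".
6. This flask gave dp = 19.3 and c = 88.5%.

    free monomer + initiator → living end + monomer in chains (k = 0.0990 M⁻¹ min⁻¹)
    free monomer + living end → monomer in chains + living end, rate k2*[living end]*[free monomer] (k = 0.0810 M⁻¹ min⁻¹)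
    monomer in chains + living end → free monomer + living end, rate k3*[living end] as long as [monomer in chains] is above zero (k = 0.00730 min⁻¹)
    free monomer → uncatalysed product (k = 4.00 × 10⁻⁴ min⁻¹)
    initiator → spent initiator (k = 0.00140 min⁻¹)

At 3.00 d monomer in chains in this flask was being made at 0.743 times the rate it was used up, each step taken net, so the chains were losing monomer on balance, and they held 45.5% of the free monomer charged, less than my estimated 68.9%. With that s, G × s gives 18.8. The neighbour charged with 0.0056 M of initiator has a ceiling of 104. With 33.0% of the free monomer charged to it in chains at 3.00 d, G × s gives 34.3, and that neighbour gave 35.1.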